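**Retrosynthetic overview**
1. Target ⇐ phenol desilylation, IBX desaturation (C5=C6) and C4–O acylation of a trans-fused bicyclic γ-hydroxy ketone.
2. Key disconnection C4–C5: a samarium diiodide ketyl (aldehyde carbon made nucleophilic) adds 7-endo to the β-carbon of an isopropenyl ketone; this closes the seven-membered ring last and sets C4.
3. Cyclopentane precursor: C1 acetate by anti reduction then Mitsunobu inversion; C3 tertiary alcohol by conjugate borylation–oxidation of a 3-isopropylcyclopentenone; isopropenyl ketone from a Weinreb amide.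
4. C3a/C8a: copper-catalysed asymmetric vinyl addition to 2-methylcyclopent-2-enone, then trans alkylation of the enolate with an α-bromo Weinreb acetamide (enolonium equivalent).
5. Ring order: the five-membered ring is the starting enone; the seven-membered ring is formed in step 9.

Labels (one-line convention): azulene numbering of the target is used for all intermediates (C1 acetoxy carbon, C3 carbinol with isopropyl, C3a ring-fusion CH, C4 aroyloxy carbon, C5=C6, C7 ketone, C8, C8a methyl-bearing carbon); α is the face of H-3a, β the face of the C8a methyl; the target is 1R,3R,3aR,4R,8aS.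

**Step 1**
Reactants: 1 2-methylcyclopent-2-en-1-one; 2 vinylmagnesium bromide; 3 2-bromo-N-methoxy-N-methylacetamide
Product: 5 2-[(1S,5S)-1-methyl-2-oxo-5-vinylcyclopentyl]-N-methoxy-N-methylacetamide, via bromomagnesium enolate 4 (not isolated)
Conditions: Cu(OTf)2 (3 mol %), chiral hydroxyalkyl imidazolinium chloride (NHC precursor, enantiomer giving the 3S-vinyl adduct, 4 mol %), 2 (1.3 equiv), Et2O, −30 °C; then 3, DMPU, −30 → 0 °C
Reagents that add atoms: none
Why: Copper-catalysed asymmetric conjugate addition sets C3a under ligand control, and the tetrasubstituted magnesium enolate is then C-alkylated (SN2) by the α-bromo amide, an enolonium equivalent, on the face anti to the new vinyl group, which sets the C8a quaternary centre with methyl cis to vinyl (vicinal trans-dialkylation of an enone).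

**Step 2**
Reactants: 5 2-[(1S,5S)-1-methyl-2-oxo-5-vinylcyclopentyl]-N-methoxy-N-methylacetamide
Product: 6 2-[(1S,5R)-1-methyl-2-oxo-5-vinylcyclopent-3-en-1-yl]-N-methoxy-N-methylacetamide
Conditions: IBX (1.5 equiv), DMSO/fluorobenzene, 70 °C
Reagents that add atoms: none
Why: IBX dehydrogenation of a ketone can only give the C2=C3 enone because C8a is quaternary, and no stereocentre is touched.

**Step 3**
Reactants: 6 2-[(1S,5R)-1-methyl-2-oxo-5-vinylcyclopent-3-en-1-yl]-N-methoxy-N-methylacetamide; 7 isopropylmagnesium chloride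
Product: 9 2-[(1S,5R)-1-methyl-2-oxo-4-(propan-2-yl)-5-vinylcyclopent-3-en-1-yl]-N-methoxy-N-methylacetamide, via silyl enol ether 8 (not isolated)
Conditions: 7 (1.4 equiv), CuBr·SMe2 (10 mol %), TMSCl, THF, −78 °C; then Pd(OAc)2 (10 mol %), O2 (1 atm), DMSO, 25 °C
Reagents that add atoms: none
Why: Copper-catalysed 1,4-addition with TMSCl trapping (the C3 centre formed anti to vinyl is temporary) followed by Saegusa–Ito oxidation of the silyl enol ether regenerates the enone with isopropyl on C3; the Weinreb amide is inert at −78 °C.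

**Step 4**
Reactants: 9 2-[(1S,5R)-1-methyl-2-oxo-4-(propan-2-yl)-5-vinylcyclopent-3-en-1-yl]-N-methoxy-N-methylacetamide
Product: 11 2-[(1S,4R,5S)-4-hydroxy-1-methyl-2-oxo-4-(propan-2-yl)-5-vinylcyclopentyl]-N-methoxy-N-methylacetamide, via tertiary boronate 10 (not isolated)
Conditions: B2pin2 (1.2 equiv), CuCl (5 mol %), NaOt-Bu (10 mol %), Xantphos (5 mol %), MeOH (2 equiv), THF, 25 °C; then H2O2 (30 %), pH 7 buffer, 0 °C
Reagents that add atoms: hydrogen peroxide, OO
Why: Copper-catalysed conjugate borylation of the β,β-disubstituted enone puts boron on C3 from the α face, anti to the C3a vinyl group, and stereoretentive C–B oxidation gives the tertiary alcohol with OH α and isopropyl β.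

**Step 5**
Reactants: 11 2-[(1S,4R,5S)-4-hydroxy-1-methyl-2-oxo-4-(propan-2-yl)-5-vinylcyclopentyl]-N-methoxy-N-methylacetamide
Product: 12 2-[(1S,2S,4R,5S)-2,4-dihydroxy-1-methyl-4-(propan-2-yl)-5-vinylcyclopentyl]-N-methoxy-N-methylacetamide
Conditions: Me4NBH(OAc)3 (5 equiv), MeCN/AcOH (1:1), −30 °C
Reagents that add atoms: none
Why: Evans–Saksena hydroxyl-directed reduction delivers hydride intramolecularly from the C3 alkoxyborohydride to the α face of C1, giving the 1,3-anti diol (C1–OH β) that the later inversion requires.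

**Step 6**
Reactants: 12 2-[(1S,2S,4R,5S)-2,4-dihydroxy-1-methyl-4-(propan-2-yl)-5-vinylcyclopentyl]-N-methoxy-N-methylacetamide; 13 isopropenylmagnesium bromide
Product: 14 1-[(1S,2S,4R,5S)-2,4-dihydroxy-1-methyl-4-(propan-2-yl)-5-vinylcyclopentyl]-3-methylbut-3-en-2-one
Conditions: 13 (4 equiv), THF, −20 → 0 °C; aqueous NH4Cl
Reagents that add atoms: none
Why: Weinreb ketone synthesis stops at the ketone through the chelated magnesium tetrahedral intermediate, two equivalents of Grignard reagent being spent on the hydroxyl groups, so the isopropenyl ketone appears only after all Grignard- and hydride-sensitive steps on the ring.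

**Step 7**
Reactants: 14 1-[(1S,2S,4R,5S)-2,4-dihydroxy-1-methyl-4-(propan-2-yl)-5-vinylcyclopentyl]-3-methylbut-3-en-2-one; 15 acetic acid
Product: 16 (1R,2S,3S,4R)-4-hydroxy-2-methyl-2-(3-methyl-2-oxobut-3-en-1-yl)-4-(propan-2-yl)-3-vinylcyclopentyl acetate
Conditions: PPh3 (2 equiv), DIAD (2 equiv, premixed), 15 (3 equiv), toluene, 0 → 40 °C
Reagents that add atoms: none
Why: Mitsunobu reaction displaces the activated secondary C1 oxygen by acetate with SN2 inversion to give the α-acetate (cis to the C3 hydroxyl), the tertiary alcohol being inert; the analogy is inversion of cyclopentanols next to a quaternary carbon in steroids.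

**Step 8**
Reactants: 16 (1R,2S,3S,4R)-4-hydroxy-2-methyl-2-(3-methyl-2-oxobut-3-en-1-yl)-4-(propan-2-yl)-3-vinylcyclopentyl acetate
Product: 18 (1R,2S,3S,4R)-3-formyl-4-hydroxy-2-methyl-2-(3-methyl-2-oxobut-3-en-1-yl)-4-(propan-2-yl)cyclopentyl acetate, via ozonide 17 (not isolated)
Conditions: O3, CH2Cl2, −78 °C, Sudan Red 7B end-point; then Me2S, −78 → 20 °C
Reagents that add atoms: ozone, [O-][O+]=O
Why: Ozonolysis with reductive work-up cleaves the electron-rich monosubstituted alkene much faster than the electron-poor enone alkene and gives the C4 aldehyde under neutral conditions that do not epimerise C3a.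

**Step 9**
Reactants: 18 (1R,2S,3S,4R)-3-formyl-4-hydroxy-2-methyl-2-(3-methyl-2-oxobut-3-en-1-yl)-4-(propan-2-yl)cyclopentyl acetate
Product: 19 (1R,3R,3aR,4R,8aS)-3,4-dihydroxy-6,8a-dimethyl-7-oxo-3-(propan-2-yl)decahydroazulen-1-yl acetate (C6 epimers)
Conditions: SmI2 (2.5 equiv), HMPA (8 equiv), t-BuOH (2 equiv), THF, −78 °C, slow addition of 18 (0.01 M)
Reagents that add atoms: none
Why: Samarium diiodide ketyl–olefin reductive cyclisation turns the aldehyde carbon into a nucleophilic ketyl that adds 7-endo to the β-carbon of the isopropenyl ketone (two normally electrophilic carbons are joined), the trans-disposed side chains rule out the five-ring pinacol, and the bulky O–samarium group takes the pseudo-equatorial α position away from the C8a methyl and C3 isopropyl groups, which sets C4 as R.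

**Step 10**
Reactants: 19 (1R,3R,3aR,4R,8aS)-3,4-dihydroxy-6,8a-dimethyl-7-oxo-3-(propan-2-yl)decahydroazulen-1-yl acetate; 20 4-[(tert-butyldimethylsilyl)oxy]benzoic acid
Product: 21 (1R,3R,3aR,4R,8aS)-1-(acetyloxy)-3-hydroxy-6,8a-dimethyl-7-oxo-3-(propan-2-yl)decahydroazulen-4-yl 4-[(tert-butyldimethylsilyl)oxy]benzoate (C6 epimers)
Conditions: 20 (1.5 equiv), DCC, DMAP (cat.), CH2Cl2, 25 °C
Reagents that add atoms: none
Why: Steglich esterification acylates the only secondary alcohol (C4–OH) with retention, the tertiary C3–OH being unreactive.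

**Step 11**
Reactants: 21 (1R,3R,3aR,4R,8aS)-1-(acetyloxy)-3-hydroxy-6,8a-dimethyl-7-oxo-3-(propan-2-yl)decahydroazulen-4-yl 4-[(tert-butyldimethylsilyl)oxy]benzoate
Product: 22 (1R,3R,3aR,4R,8aS)-1-(acetyloxy)-3-hydroxy-6,8a-dimethyl-7-oxo-3-(propan-2-yl)-1,2,3,3a,4,7,8,8a-octahydroazulen-4-yl 4-[(tert-butyldimethylsilyl)oxy]benzoate
Conditions: IBX (2 equiv), DMSO/fluorobenzene, 70 °C
Reagents that add atoms: none
Why: IBX dehydrogenation of the C7 ketone can only proceed toward C6–C5 because C8 is attached to the quaternary C8a, which gives the conjugated C5=C6 enone and removes the C6 epimer mixture.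

**Step 12**
Reactants: 22 (1R,3R,3aR,4R,8aS)-1-(acetyloxy)-3-hydroxy-6,8a-dimethyl-7-oxo-3-(propan-2-yl)-1,2,3,3a,4,7,8,8a-octahydroazulen-4-yl 4-[(tert-butyldimethylsilyl)oxy]benzoate
Product: 23 (1R,3R,3aR,4R,8aS)-1-(acetyloxy)-3-hydroxy-6,8a-dimethyl-7-oxo-3-(propan-2-yl)-1,2,3,3a,4,7,8,8a-octahydroazulen-4-yl 4-hydroxybenzoate (CNP0087181.5)
Conditions: HF·pyridine, THF, 0 °C
Reagents that add atoms: none
Why: Fluoride-mediated desilylation cleaves the aryl silyl ether selectively under non-basic conditions that leave the acetate, the benzoate, the γ-acyloxy enone and the tertiary alcohol intact.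

**Compound list**
1 | 2-methylcyclopent-2-en-1-one | CC1=CCCC1=O | starting material
2 | vinylmagnesium bromide | C=C[Mg]Br | starting material
3 | 2-bromo-N-methoxy-N-methylacetamide | CON(C)C(=O)CBr | starting material
4 | bromomagnesium (S)-2-methyl-3-vinylcyclopent-1-en-1-olate (not isolated) | C=C[C@@H]1CCC(O[Mg]Br)=C1C | intermediate
5 | 2-[(1S,5S)-1-methyl-2-oxo-5-vinylcyclopentyl]-N-methoxy-N-methylacetamide | O=C1CC[C@@H](C=C)[C@]1(C)CC(=O)N(C)OC | intermediate
6 | 2-[(1S,5R)-1-methyl-2-oxo-5-vinylcyclopent-3-en-1-yl]-N-methoxy-N-methylacetamide | O=C1C=C[C@@H](C=C)[C@]1(C)CC(=O)N(C)OC | intermediate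
7 | isopropylmagnesium chloride | CC(C)[Mg]Cl | starting material
8 | 2-[(1S,4R,5R)-1-methyl-4-(propan-2-yl)-2-(trimethylsilyloxy)-5-vinylcyclopent-2-en-1-yl]-N-methoxy-N-methylacetamide (not isolated) | C[Si](C)(C)OC1=C[C@H](C(C)C)[C@@H](C=C)[C@]1(C)CC(=O)N(C)OC | intermediate
9 | 2-[(1S,5R)-1-methyl-2-oxo-4-(propan-2-yl)-5-vinylcyclopent-3-en-1-yl]-N-methoxy-N-methylacetamide | O=C1C=C(C(C)C)[C@@H](C=C)[C@]1(C)CC(=O)N(C)OC | intermediate
10 | 2-[(1S,4S,5R)-1-methyl-2-oxo-4-(propan-2-yl)-4-(4,4,5,5-tetramethyl-1,3,2-dioxaborolan-2-yl)-5-vinylcyclopentyl]-N-methoxy-N-methylacetamide (not isolated) | O=C1C[C@@](B2OC(C)(C)C(C)(C)O2)(C(C)C)[C@@H](C=C)[C@]1(C)CC(=O)N(C)OC | intermediate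
11 | 2-[(1S,4R,5S)-4-hydroxy-1-methyl-2-oxo-4-(propan-2-yl)-5-vinylcyclopentyl]-N-methoxy-N-methylacetamide | O=C1C[C@@](O)(C(C)C)[C@@H](C=C)[C@]1(C)CC(=O)N(C)OC | intermediate
12 | 2-[(1S,2S,4R,5S)-2,4-dihydroxy-1-methyl-4-(propan-2-yl)-5-vinylcyclopentyl]-N-methoxy-N-methylacetamide | O[C@H]1C[C@@](O)(C(C)C)[C@@H](C=C)[C@]1(C)CC(=O)N(C)OC | intermediate
13 | isopropenylmagnesium bromide | CC(=C)[Mg]Br | starting material
14 | 1-[(1S,2S,4R,5S)-2,4-dihydroxy-1-methyl-4-(propan-2-yl)-5-vinylcyclopentyl]-3-methylbut-3-en-2-one | O[C@H]1C[C@@](O)(C(C)C)[C@@H](C=C)[C@]1(C)CC(=O)C(C)=C | intermediate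
15 | acetic acid | CC(=O)O | starting material
16 | (1R,2S,3S,4R)-4-hydroxy-2-methyl-2-(3-methyl-2-oxobut-3-en-1-yl)-4-(propan-2-yl)-3-vinylcyclopentyl acetate | CC(=O)O[C@@H]1C[C@@](O)(C(C)C)[C@@H](C=C)[C@]1(C)CC(=O)C(C)=C | intermediate
17 | 1,2,4-trioxolane (ozonide) of the vinyl group of 16 (not isolated) | CC(=O)O[C@@H]1C[C@@](O)(C(C)C)[C@@H](C2OOCO2)[C@]1(C)CC(=O)C(C)=C | intermediate
18 | (1R,2S,3S,4R)-3-formyl-4-hydroxy-2-methyl-2-(3-methyl-2-oxobut-3-en-1-yl)-4-(propan-2-yl)cyclopentyl acetate | CC(=O)O[C@@H]1C[C@@](O)(C(C)C)[C@@H](C=O)[C@]1(C)CC(=O)C(C)=C | intermediate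
19 | (1R,3R,3aR,4R,8aS)-3,4-dihydroxy-6,8a-dimethyl-7-oxo-3-(propan-2-yl)decahydroazulen-1-yl acetate (C6 epimers) | CC(=O)O[C@@H]1C[C@@](O)(C(C)C)[C@H]2[C@H](O)CC(C)C(=O)C[C@]12C | intermediate
20 | 4-[(tert-butyldimethylsilyl)oxy]benzoic acid | CC(C)(C)[Si](C)(C)Oc1ccc(cc1)C(=O)O | starting material
21 | (1R,3R,3aR,4R,8aS)-1-(acetyloxy)-3-hydroxy-6,8a-dimethyl-7-oxo-3-(propan-2-yl)decahydroazulen-4-yl 4-[(tert-butyldimethylsilyl)oxy]benzoate (C6 epimers) | CC(=O)O[C@@H]1C[C@@](O)(C(C)C)[C@H]2[C@H](OC(=O)c3ccc(O[Si](C)(C)C(C)(C)C)cc3)CC(C)C(=O)C[C@]12C | intermediate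
22 | (1R,3R,3aR,4R,8aS)-1-(acetyloxy)-3-hydroxy-6,8a-dimethyl-7-oxo-3-(propan-2-yl)-1,2,3,3a,4,7,8,8a-octahydroazulen-4-yl 4-[(tert-butyldimethylsilyl)oxy]benzoate | CC(=O)O[C@@H]1C[C@@](O)(C(C)C)[C@H]2[C@H](OC(=O)c3ccc(O[Si](C)(C)C(C)(C)C)cc3)C=C(C)C(=O)C[C@]12C | intermediate
23 | (1R,3R,3aR,4R,8aS)-1-(acetyloxy)-3-hydroxy-6,8a-dimethyl-7-oxo-3-(propan-2-yl)-1,2,3,3a,4,7,8,8a-octahydroazulen-4-yl 4-hydroxybenzoate | CC(=O)O[C@@H]1C[C@@](O)(C(C)C)[C@H]2[C@H](OC(=O)c3ccc(O)cc3)C=C(C)C(=O)C[C@]12C | target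

**Step count**
Total steps: 12. Longest linear sequence: 12 steps (from 1).

**Three steps most likely to fail, with fallbacks**

Step 1. The ligand-controlled addition of a vinyl Grignard reagent to an α-substituted enone, and the one-pot alkylation of a hindered magnesium enolate, may give low ee or low conversion. The fallback sets out from 1: rhodium-catalysed asymmetric 1,4-addition of potassium vinyltrifluoroborate ([Rh(C2H4)2Cl]2, chiral diene ligand, KOH, dioxane/H2O) gives (3S)-2-methyl-3-vinylcyclopentan-1-one F1 as C2 epimers. TMSCl/NaI/Et3N in MeCN converts it into the thermodynamic tetrasubstituted silyl enol ether F2. MeLi in THF then releases the lithium enolate regiospecifically, and alkylation with 3 (HMPA, −78 → 0 °C) anti to vinyl comes back to the route at 5.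

Step 7. Intermolecular Mitsunobu inversion at the neopentyl-type C1 carbinol may stall or eliminate. The fallback sets out from 12, before the Grignard step: PPh3/DIAD in THF without external acid lets the Weinreb carbonyl oxygen displace the activated C1 oxygen intramolecularly with inversion, and aqueous hydrolysis of the O-alkyl imidate gives the cis-fused γ-lactone (3aS,4S,5R,6aR)-5-hydroxy-3a-methyl-5-(propan-2-yl)-4-vinylhexahydro-2H-cyclopenta[b]furan-2-one F3. Isopropenyllithium (THF, −78 °C) opens the lactone to the hydroxy enone F4, which now carries the C1 hydroxyl on the α face. Ac2O/pyridine/DMAP acetylates the secondary alcohol and comes back to the route at 16.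

Step 9. The 7-endo ketyl addition may lose to simple aldehyde or enone reduction, or give the wrong C4 epimer. The fallback sets out from 18: chemoselective Nozaki–Hiyama–Kishi vinylation of the aldehyde (vinyl bromide, CrCl2, NiCl2 cat., DMF) gives the allylic alcohol F5 as carbinol epimers. Ring-closing metathesis with the second-generation Grubbs catalyst (toluene, 80 °C) closes the seven-membered ring at C5=C6 and gives the γ-hydroxy enone F6 after separation of the C4 epimers. The 4R epimer is esterified with 20 (DCC, DMAP), and the 4S epimer is converted by Mitsunobu inversion with 20; both come back to the route at 22.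

**Further compounds**
F1 | step 1 | (3S)-2-methyl-3-vinylcyclopentan-1-one (C2 epimers) | C=C[C@@H]1CCC(=O)C1C
F2 | step 1 | (S)-trimethyl[(2-methyl-3-vinylcyclopent-1-en-1-yl)oxy]silane | C=C[C@@H]1CCC(O[Si](C)(C)C)=C1C
F3 | step 7 | (3aS,4S,5R,6aR)-5-hydroxy-3a-methyl-5-(propan-2-yl)-4-vinylhexahydro-2H-cyclopenta[b]furan-2-one | O2[C@@H]1C[C@@](O)(C(C)C)[C@@H](C=C)[C@]1(C)CC2=O
F4 | step 7 | 1-[(1S,2R,4R,5S)-2,4-dihydroxy-1-methyl-4-(propan-2-yl)-5-vinylcyclopentyl]-3-methylbut-3-en-2-one | O[C@@H]1C[C@@](O)(C(C)C)[C@@H](C=C)[C@]1(C)CC(=O)C(C)=C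
F5 | step 9 | (1R,2S,3R,4R)-4-hydroxy-3-(1-hydroxyprop-2-en-1-yl)-2-methyl-2-(3-methyl-2-oxobut-3-en-1-yl)-4-(propan-2-yl)cyclopentyl acetate (carbinol epimers) | CC(=O)O[C@@H]1C[C@@](O)(C(C)C)[C@@H](C(O)C=C)[C@]1(C)CC(=O)C(C)=C
F6 | step 9 | (1R,3R,3aR,4R,8aS)-3,4-dihydroxy-6,8a-dimethyl-7-oxo-3-(propan-2-yl)-1,2,3,3a,4,7,8,8a-octahydroazulen-1-yl acetate | CC(=O)O[C@@H]1C[C@@](O)(C(C)C)[C@H]2[C@H](O)C=C(C)C(=O)C[C@]12C
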